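**Retrosynthetic overview**

1. Locants used throughout: cyclohexene ring C1 (bears the C7H2OBz arm)=C2, C3 (OBz), then C4, C5, C6 (the three carbinols, C6 next to C1).
2. Last disconnection: the C5–C6 bond between two carbinol carbons, i.e. two aldehyde carbons of like polarity, joined by a reductive pinacol-type cyclisation with trivalent titanium. It closes the only carbocycle, sets C5 and C6 and gives the target with no later step.
3. Precursor: a lactol–aldehyde (a 2,3-unsaturated hexodialdo-1,5-pyranose) that already carries both benzoates and the C3/C4 stereocentres, bought as C4/C5 of D-galactal.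
4. Enabling feature: the free C4–OH. In the precursor it is the ring oxygen of a six-membered lactol (pyran ring O4–C4–C3–C2=C1–C6) that masks the C6 aldehyde and locks C1=C2 cis; once the lactol opens it chelates the metal to the C5 aldehyde and steers the new stereocentres.
5. Precursor from D-galactal: C7 by 2-iodination and Stille hydroxymethylation, Ferrier rearrangement to shift the double bond and shed the former O3, then oxidation of the primary alcohol. Ring order: pyran ring bought; cyclohexene ring formed last, as the pyran ring opens.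

Key step: step 9

Remark: lactol 10 should be an anomeric mixture (partly hydrated at the aldehyde). Both anomers open to the same hydroxy enal 11, so the anomeric configuration of 7–10 is of no consequence (α is drawn for 7–9). Sugar locants are used in the names of 1–10.

**Route**

Step 1
Reactants: 1 D-galactal
Product: 3 3,4-di-O-benzoyl-6-O-(tert-butyldiphenylsilyl)-D-galactal, via 6-O-silyl galactal 2 (not isolated)
Conditions: TBDPSCl (1.05 equiv), pyridine, 0 °C; then BzCl (2.5 equiv), DMAP (cat.), 0 °C to rt
Reagents that add atoms: tert-butyl(chloro)diphenylsilane CC(C)(C)[Si](Cl)(c1ccccc1)c1ccccc1; benzoyl chloride O=C(Cl)c1ccccc1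
Why: The silyl chloride should react selectively at the primary 6-OH and benzoyl chloride then esterifies both secondary hydroxyls (nucleophilic acyl substitution, DMAP catalysis), so that O3 becomes the later Ferrier leaving group and O4 already carries a benzoate of the target; no stereocentre is changed.

Step 2
Reactants: 3 3,4-di-O-benzoyl-6-O-(tert-butyldiphenylsilyl)-D-galactal
Product: 4 3,4-di-O-benzoyl-6-O-(tert-butyldiphenylsilyl)-2-iodo-D-galactal
Conditions: NIS (1.2 equiv), AgNO3 (20 mol %), MeCN, 80 °C
Reagents that add atoms: N-iodosuccinimide O=C1CCC(=O)N1I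
Why: Electrophilic iodination of the enol ether (iodonium addition at C2, then loss of the C2 proton from the oxocarbenium ion), the known AgNO3/NIS 2-halogenation of acylated glycals, should give the vinyl iodide without touching the stereocentres.

Step 3
Reactants: 4 3,4-di-O-benzoyl-6-O-(tert-butyldiphenylsilyl)-2-iodo-D-galactal
Product: 5 3,4-di-O-benzoyl-6-O-(tert-butyldiphenylsilyl)-2-C-(hydroxymethyl)-D-galactal
Conditions: Bu3SnCH2OH (1.5 equiv), Pd(PPh3)4 (5 mol %), 1,4-dioxane, 90 °C
Reagents that add atoms: (tributylstannyl)methanol CCCC[Sn](CCCC)(CCCC)CO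
Why: Migita–Kosugi–Stille coupling of the vinyl iodide with the hydroxymethylstannane installs the future C7; glycal 3-esters ionise poorly under zerovalent palladium, so the allylic benzoate should survive, and a benzoyl shift to the new hydroxyl would be harmless because step 4 acylates whichever hydroxyl is free.

Step 4
Reactants: 5 3,4-di-O-benzoyl-6-O-(tert-butyldiphenylsilyl)-2-C-(hydroxymethyl)-D-galactal
Product: 6 3,4-di-O-benzoyl-2-C-(benzoyloxymethyl)-6-O-(tert-butyldiphenylsilyl)-D-galactal
Conditions: BzCl (1.3 equiv), pyridine, DMAP (cat.), CH2Cl2, 0 °C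
Reagents that add atoms: benzoyl chloride O=C(Cl)c1ccccc1
Why: Standard acylation of the remaining hydroxyl (nucleophilic acyl substitution, DMAP catalysis) installs the second benzoate of the target.

Step 5
Reactants: 6 3,4-di-O-benzoyl-2-C-(benzoyloxymethyl)-6-O-(tert-butyldiphenylsilyl)-D-galactal
Product: 7 4-methoxybenzyl 4-O-benzoyl-2-C-(benzoyloxymethyl)-6-O-(tert-butyldiphenylsilyl)-2,3-dideoxy-α-D-threo-hex-2-enopyranoside
Conditions: 4-methoxybenzyl alcohol (1.5 equiv), BF3·OEt2 (0.3 equiv), CH2Cl2, −40 to −20 °C
Reagents that add atoms: 4-methoxybenzyl alcohol COc1ccc(CO)cc1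
Why: Ferrier rearrangement: BF3 ionises the secondary allylic 3-benzoate with the help of the ring oxygen and the alcohol adds at the anomeric carbon of the allyl oxocarbenium ion, which moves the double bond to C2=C3 (the future C1=C2 of the target) and leaves the more stable trisubstituted alkene with a primary benzoate; the anomeric centre (expected mainly α by the anomeric effect) is lost later, and C4 and C5 are untouched.

Step 6
Reactants: 7 4-methoxybenzyl 4-O-benzoyl-2-C-(benzoyloxymethyl)-6-O-(tert-butyldiphenylsilyl)-2,3-dideoxy-α-D-threo-hex-2-enopyranoside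
Product: 8 4-methoxybenzyl 4-O-benzoyl-2-C-(benzoyloxymethyl)-2,3-dideoxy-α-D-threo-hex-2-enopyranoside
Conditions: HF·pyridine, pyridine, THF, 0 °C to rt
Reagents that add atoms: none
Why: Fluoride-mediated silyl ether cleavage under buffered, weakly acidic conditions should free the primary alcohol without acyl migration and without opening the allylic acetal.

Step 7
Reactants: 8 4-methoxybenzyl 4-O-benzoyl-2-C-(benzoyloxymethyl)-2,3-dideoxy-α-D-threo-hex-2-enopyranoside
Product: 9 4-methoxybenzyl 4-O-benzoyl-2-C-(benzoyloxymethyl)-2,3-dideoxy-α-D-threo-hex-2-enodialdo-1,5-pyranoside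
Conditions: Dess–Martin periodinane (1.3 equiv), CH2Cl2, 0 °C to rt; base-free work-up (filtration through silica)
Reagents that add atoms: none
Why: Dess–Martin oxidation turns the primary alcohol into the aldehyde without base, which matters because the 4-benzoate is both allylic and β to the new carbonyl.

Step 8
Reactants: 9 4-methoxybenzyl 4-O-benzoyl-2-C-(benzoyloxymethyl)-2,3-dideoxy-α-D-threo-hex-2-enodialdo-1,5-pyranoside
Product: 10 4-O-benzoyl-2-C-(benzoyloxymethyl)-2,3-dideoxy-D-threo-hex-2-enodialdo-1,5-pyranose
Conditions: DDQ (1.5 equiv), CH2Cl2–H2O (10:1), 0 °C to rt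
Reagents that add atoms: water O
Why: Oxidative cleavage of the 4-methoxybenzyl acetal by DDQ (benzylic hydride abstraction, loss of 4-methoxybenzaldehyde and capture of the allylic pyranosyl cation by water at the anomeric carbon) should unmask the lactol under neutral conditions that do not isomerise it to the open (E)-enal.

Step 9
Reactants: 10 4-O-benzoyl-2-C-(benzoyloxymethyl)-2,3-dideoxy-D-threo-hex-2-enodialdo-1,5-pyranose
Product: 12 [(3R,4R,5R,6S)-3-(benzoyloxy)-4,5,6-trihydroxycyclohex-1-en-1-yl]methyl benzoate (target), via open-chain hydroxy dialdehyde 11 (not isolated)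
Conditions: Cp2TiCl2 [(C5H5)2TiCl2] (3 equiv), Zn dust (6 equiv), THF, rt (gives Cp2TiCl); then 10 added slowly (0.01 M), 0 °C to rt; 1 M HCl work-up
Reagents that add atoms: none
Why: Ring–chain tautomerism of lactol 10, helped by the Lewis-acidic titanium and zinc salts, frees the (Z)-hydroxy enal 11; Cp2TiCl (trivalent titanium) reduces only the conjugated C6 aldehyde to an O-titanated allyl radical, which attacks the metal-bound C5 carbonyl through C6, a second Cp2TiCl captures the resulting oxygen radical, and HCl releases the diol from the titanium diolate. The closest known reactions are the Cp2TiCl pinacol coupling of α,β-unsaturated aldehydes and its cross version with aliphatic aldehydes, the Cp2TiPh closure of 1,6-dials to trans-cyclohexane-1,2-diols and the SmI2 pinacol cyclisation of sugar-derived hexodialdoses to cyclitols. The cyclohexene ring closes in a 6-exo-trig sense on the C5 carbonyl, and coupling through the β-carbon C2 is excluded because it would make a four-membered ring. C5 is set by the C4 stereocentre through chelation: the C4 hydroxyl and the C5 carbonyl oxygen hold one metal in a nearly planar five-membered ring, and C6, tied to C4 through C1=C2–C3, can reach only the carbonyl face on the C3 side of that ring, so the chelate is cis-fused to the new ring and O4 and O5 end up cis (O5 equatorial, O4 axial, O3 pseudoaxial and anti to O4). C6 is set by allylic strain: the enal reacts as the s-trans rotamer with the titanoxy group turned toward C7 and away from C3, which places this bulky group pseudoequatorial and trans to O5. The step needs chemoselective reduction of one aldehyde and a cis C1=C2 bond; the conjugation of C6 secures the first (the saturated aldehyde and the benzoates should be inert to Cp2TiCl) and the lactol ring, which can only open to the cis enal, secures the second.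

**Compound list**

1 | D-galactal (1,5-anhydro-2-deoxy-D-lyxo-hex-1-enitol) | OC[C@H]1OC=C[C@@H](O)[C@H]1O | starting material
2 | 6-O-(tert-butyldiphenylsilyl)-D-galactal | CC(C)(C)[Si](OC[C@H]1OC=C[C@@H](O)[C@H]1O)(c1ccccc1)c1ccccc1 | intermediate
3 | 3,4-di-O-benzoyl-6-O-(tert-butyldiphenylsilyl)-D-galactal | CC(C)(C)[Si](OC[C@H]1OC=C[C@@H](OC(=O)c2ccccc2)[C@H]1OC(=O)c1ccccc1)(c1ccccc1)c1ccccc1 | intermediate
4 | 3,4-di-O-benzoyl-6-O-(tert-butyldiphenylsilyl)-2-iodo-D-galactal | CC(C)(C)[Si](OC[C@H]1OC=C(I)[C@@H](OC(=O)c2ccccc2)[C@H]1OC(=O)c1ccccc1)(c1ccccc1)c1ccccc1 | intermediate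
5 | 3,4-di-O-benzoyl-6-O-(tert-butyldiphenylsilyl)-2-C-(hydroxymethyl)-D-galactal | CC(C)(C)[Si](OC[C@H]1OC=C(CO)[C@@H](OC(=O)c2ccccc2)[C@H]1OC(=O)c1ccccc1)(c1ccccc1)c1ccccc1 | intermediate
6 | 3,4-di-O-benzoyl-2-C-(benzoyloxymethyl)-6-O-(tert-butyldiphenylsilyl)-D-galactal | CC(C)(C)[Si](OC[C@H]1OC=C(COC(=O)c2ccccc2)[C@@H](OC(=O)c2ccccc2)[C@H]1OC(=O)c1ccccc1)(c1ccccc1)c1ccccc1 | intermediate
7 | 4-methoxybenzyl 4-O-benzoyl-2-C-(benzoyloxymethyl)-6-O-(tert-butyldiphenylsilyl)-2,3-dideoxy-α-D-threo-hex-2-enopyranoside | COc1ccc(CO[C@H]2O[C@H](CO[Si](c3ccccc3)(c3ccccc3)C(C)(C)C)[C@H](OC(=O)c3ccccc3)C=C2COC(=O)c2ccccc2)cc1 | intermediate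
8 | 4-methoxybenzyl 4-O-benzoyl-2-C-(benzoyloxymethyl)-2,3-dideoxy-α-D-threo-hex-2-enopyranoside | COc1ccc(CO[C@H]2O[C@H](CO)[C@H](OC(=O)c3ccccc3)C=C2COC(=O)c2ccccc2)cc1 | intermediate
9 | 4-methoxybenzyl 4-O-benzoyl-2-C-(benzoyloxymethyl)-2,3-dideoxy-α-D-threo-hex-2-enodialdo-1,5-pyranoside | COc1ccc(CO[C@H]2O[C@H](C=O)[C@H](OC(=O)c3ccccc3)C=C2COC(=O)c2ccccc2)cc1 | intermediate
10 | 4-O-benzoyl-2-C-(benzoyloxymethyl)-2,3-dideoxy-D-threo-hex-2-enodialdo-1,5-pyranose (lactol, anomeric mixture) | OC1O[C@H](C=O)[C@H](OC(=O)c2ccccc2)C=C1COC(=O)c1ccccc1 | intermediate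
11 | (2Z,4R,5S)-4-(benzoyloxy)-2-[(benzoyloxy)methyl]-5-hydroxyhex-2-enedial (open-chain tautomer of 10) | O=C/C(COC(=O)c1ccccc1)=C\[C@@H](OC(=O)c1ccccc1)[C@H](O)C=O | intermediate
12 | [(3R,4R,5R,6S)-3-(benzoyloxy)-4,5,6-trihydroxycyclohex-1-en-1-yl]methyl benzoate | O=C(OCC1=C[C@@H](OC(=O)c2ccccc2)[C@H](O)[C@H](O)[C@H]1O)c1ccccc1 | target

**Totals**

Total step count: 9. Longest linear sequence: 9 steps (from D-galactal).

**Steps most likely to fail**

Step 9. What may go wrong: closure through the s-cis enal rotamer or through a poorly organised chelate, i.e. poor facial selectivity at the allylic carbon C6. Over-reduction of the allyl radical before it closes, with loss of the allylic benzoate, is a second danger and argues for slow addition to excess reagent. Fallback: from 10 the cyclisation is run as in step 9 and the C6 configuration is set afterwards by reduction instead of by the cyclisation. The crude product, containing the C6-epimeric triol F1, is oxidised at the allylic carbinol only with MnO2 (CH2Cl2, rt) to the C6 enone F2. F2 is then reduced with Me4NBH(OAc)3 in MeCN/AcOH at −20 °C (hydroxyl-directed Evans–Saksena reduction). Boron bound to the C4/C5 hydroxyls on the lower face should deliver hydride to that face of the ketone and give the 5,6-trans alcohol, which returns to 12.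

Step 5. What may go wrong: ionisation at the primary C7 benzoate instead of the secondary 3-benzoate, so that the alcohol is captured with the double bond exocyclic. Fallback: from 6 this outcome is accepted and converged in a second operation. The 2-C-methylene glycoside F3 is isomerised with PdCl2(MeCN)2 (divalent palladium, 5 mol %, THF, rt). This [3,3] allylic ester transposition should move the 3-benzoate to the exocyclic carbon and the double bond into the ring, which gives 7.

Step 7. What may go wrong: β-elimination of benzoic acid from the new aldehyde, whose 4-benzoate is both allylic and β to the carbonyl, during oxidation, chromatography or the following acetal cleavage. Fallback: from 6 the aldehyde is made while the double bond is still in the glycal position, where the 4-benzoate is not allylic, and the lactol is unmasked by hydration instead of by oxidative acetal cleavage. HF·pyridine gives the primary alcohol glycal F4, Dess–Martin oxidation gives the glycal aldehyde F5, and a Ferrier-type hydration (InCl3 cat., MeCN–H2O, rt) then gives 10 directly, bypassing 7–9.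

**Further compounds**

F1 | step 9 | [(3R,4R,5R,6R)-3-(benzoyloxy)-4,5,6-trihydroxycyclohex-1-en-1-yl]methyl benzoate (C6 epimer of 12) | O=C(OCC1=C[C@@H](OC(=O)c2ccccc2)[C@H](O)[C@H](O)[C@@H]1O)c1ccccc1
F2 | step 9 | C6 ketone of 12, [3-(benzoyloxy)-4,5-dihydroxy-6-oxocyclohex-1-en-1-yl]methyl benzoate with C3, C4, C5 as in 12 | O=C(OCC1=C[C@@H](OC(=O)c2ccccc2)[C@H](O)[C@H](O)C1=O)c1ccccc1
F3 | step 5 | 4-methoxybenzyl 3,4-di-O-benzoyl-6-O-(tert-butyldiphenylsilyl)-2-deoxy-2-C-methylene-α-D-lyxo-hexopyranoside | COc1ccc(CO[C@H]2O[C@H](CO[Si](c3ccccc3)(c3ccccc3)C(C)(C)C)[C@H](OC(=O)c3ccccc3)[C@H](OC(=O)c3ccccc3)C2=C)cc1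
F4 | step 7 | 3,4-di-O-benzoyl-2-C-(benzoyloxymethyl)-D-galactal | OC[C@H]1OC=C(COC(=O)c2ccccc2)[C@@H](OC(=O)c2ccccc2)[C@H]1OC(=O)c1ccccc1
F5 | step 7 | 3,4-di-O-benzoyl-2-C-(benzoyloxymethyl)-D-galactal 6-aldehyde (1,5-anhydro-2-deoxy-D-lyxo-hex-1-enodialdose derivative) | O=C[C@H]1OC=C(COC(=O)c2ccccc2)[C@@H](OC(=O)c2ccccc2)[C@H]1OC(=O)c1ccccc1
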